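**Plan**

- Cuts: the two galloyl C–O bonds (O3, O5) go first. Ring A is then dismantled at C5–C6, C7–C8, C4a–C5 and C8–C8a, leaving a ring C dihydropyranyl diazomethyl ketone (C4a=C8a plus C5 and C8) and a siloxyethyne (C6, C7). Ring C is cut at the acetyl–C8a bond, at C4a–C8a and at C2–C3.
- Enabling feature: ring A has oxygen on C5, C7 and C8a (1,3,5) and is fused to ring C along C4a–C8a, so this edge can begin as the enol ether C=C of ring C. The annulation delivers O5 as a free phenol and O7 as a silyl ether, which is the distinction a 5-gallate with a free 7-OH requires.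
- Forward order: ring B arrives with the aldehyde, and allylboration joins C2–C3. Hydroformylation adds C8a and ring C closes (lactol, then δ-lactone). Enol phosphate coupling brings in C5 and C8, followed by diazo transfer, and ring A is grown last. Acetal removal, double galloylation, desilylation and hydrogenolysis finish the route.
- Stereochemistry: C2 and C3 (both R, cis) are set together by one reagent-controlled syn-alkoxyallylboration, with the chirality coming from (+)-α-pinene. Neither the C2–O1 nor the C3–O bond is broken afterwards.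

Key step: step 8

Remark: flavan numbering (O1, C2, C3, C4, C4a, C5 to C8, C8a) is used for the atoms of every intermediate. All compounds marked as starting material in the list are assumed to be purchased.

**Step 1**
Reactants: 1 3,4,5-tris(benzyloxy)benzaldehyde; 2 allyl methoxymethyl ether; 3 (−)-B-methoxydiisopinocampheylborane (derived from (+)-α-pinene)
Product: 6 (1R,2R)-2-(methoxymethoxy)-1-[3,4,5-tris(benzyloxy)phenyl]but-3-en-1-ol, via allyllithium 4 (not isolated), via allylborane 5 (not isolated)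
Conditions: 2, s-BuLi, THF, −78 °C; 3, −78 °C; BF3·OEt2, then 1, −78 °C; NaOH, H2O2, 0 °C to rt
Reagents that add atoms: none
Why: Brown asymmetric alkoxyallylboration: chelated (Z)-allyllithium 4 gives (Z)-γ-alkoxyallylborane 5, whose closed chair transition state turns the Z geometry into the syn (threo) relation while the isopinocampheyl groups direct addition to the Si face of 1, so C2 and C3 are both set as R and become cis once O1 and C4 are tied into ring C.

**Step 2**
Reactants: 6 (1R,2R)-2-(methoxymethoxy)-1-[3,4,5-tris(benzyloxy)phenyl]but-3-en-1-ol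
Product: 8 (5R,6R)-5-(methoxymethoxy)-6-[3,4,5-tris(benzyloxy)phenyl]oxan-2-ol (both anomers), via hydroxy aldehyde 7 (not isolated)
Conditions: Rh(acac)(CO)2 (1 mol %), BIPHEPHOS (2 mol %), CO and H2 (5 bar each), THF, 60 °C
Reagents that add atoms: carbon monoxide [C-]#[O+]
Why: Linear-selective rhodium-catalysed hydroformylation of a terminal alkene with a bulky chelating diphosphite places the formyl carbon (future C8a) on the terminal carbon (C4a), which supplies the fifth ring carbon that hydroboration–oxidation would lack (that sequence ends in a five-membered lactone), and δ-hydroxy aldehyde 7 closes spontaneously to the six-membered lactol.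

**Step 3**
Reactants: 8 (5R,6R)-5-(methoxymethoxy)-6-[3,4,5-tris(benzyloxy)phenyl]oxan-2-ol
Product: 9 (5R,6R)-5-(methoxymethoxy)-6-[3,4,5-tris(benzyloxy)phenyl]oxan-2-one
Conditions: nPr4N[RuO4] (5 mol %), N-methylmorpholine N-oxide, 4 Å MS, CH2Cl2, rt
Reagents that add atoms: none
Why: Ley–Griffith oxidation converts lactols to lactones under neutral conditions that leave the benzyl ethers, the acetal and both stereocentres untouched.

**Step 4**
Reactants: 9 (5R,6R)-5-(methoxymethoxy)-6-[3,4,5-tris(benzyloxy)phenyl]oxan-2-one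
Product: 11 (2R,3R)-3-(methoxymethoxy)-2-[3,4,5-tris(benzyloxy)phenyl]-3,4-dihydro-2H-pyran-6-yl diphenyl phosphate, via potassium enolate 10 (not isolated)
Conditions: KN(SiMe3)2, (PhO)2P(O)Cl, HMPA, THF, −78 °C
Reagents that add atoms: diphenyl chlorophosphate O=P(Cl)(Oc1ccccc1)Oc1ccccc1
Why: Kinetic enolisation of a δ-lactone and O-phosphorylation of enolate 10 is the standard entry to cyclic ketene acetal phosphates, and the C3 alkoxy group sits γ to the carbonyl, so no β-elimination path exists.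

**Step 5**
Reactants: 11 (2R,3R)-3-(methoxymethoxy)-2-[3,4,5-tris(benzyloxy)phenyl]-3,4-dihydro-2H-pyran-6-yl diphenyl phosphate
Product: 13 1-[(2R,3R)-3-(methoxymethoxy)-2-[3,4,5-tris(benzyloxy)phenyl]-3,4-dihydro-2H-pyran-6-yl]ethan-1-one, via ethoxyvinyl diene 12 (not isolated)
Conditions: CH2=C(OEt)SnBu3, Pd(PPh3)4 (5 mol %), LiCl, THF, reflux; then 1 M HCl, THF, 0 °C
Reagents that add atoms: tributyl(1-ethoxyvinyl)stannane C=C(OCC)[Sn](CCCC)(CCCC)CCCC; water O
Why: Stille coupling: zerovalent palladium inserts into the C–O bond of the ketene acetal phosphate and transfers the 1-ethoxyvinyl group (C5 and C8), and in diene 12 the acyclic enol ether is protonated at its terminal CH2 much faster than the ring enol ether, which is then deactivated by conjugation with the new acetyl group.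

**Step 6**
Reactants: 13 1-[(2R,3R)-3-(methoxymethoxy)-2-[3,4,5-tris(benzyloxy)phenyl]-3,4-dihydro-2H-pyran-6-yl]ethan-1-one
Product: 16 2-diazo-1-[(2R,3R)-3-(methoxymethoxy)-2-[3,4,5-tris(benzyloxy)phenyl]-3,4-dihydro-2H-pyran-6-yl]ethan-1-one, via lithium enolate 14 (not isolated), via trifluoroacetyl diketone 15 (not isolated)
Conditions: LiN(SiMe3)2, THF, −78 °C; CF3CO2CH2CF3; dilute HCl wash; then 4-acetamidobenzenesulfonyl azide, Et3N, H2O (1 equiv), MeCN, rt
Reagents that add atoms: 4-acetamidobenzenesulfonyl azide CC(=O)Nc1ccc(cc1)S(=O)(=O)N=[N+]=[N-]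
Why: Detrifluoroacetylative diazo transfer (Danheiser modification of the Regitz reaction): the kinetic cross-conjugated enolate 14 is trifluoroacetylated at the methyl carbon and the activated diketone 15 takes up N2 from the sulfonyl azide with loss of the trifluoroacetyl group, a sequence designed for enones because it avoids diazomethane and its dipolar addition to the C=C bond.

**Step 7**
Reactants: 17 acetylene; 18 triisopropylsilyl trifluoromethanesulfonate
Product: 21 (triisopropylsiloxy)ethyne, via lithium acetylide 19 (not isolated), via lithium ethynolate 20 (not isolated)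
Conditions: 17 (excess), n-BuLi, THF, −78 °C; t-BuOOLi (t-BuOOH + LiN(SiMe3)2, THF, −78 °C), −78 to 0 °C; 18, −78 °C to rt; distillation
Reagents that add atoms: tert-butyl hydroperoxide CC(C)(C)OO
Why: Electrophilic oxygenation of a lithium acetylide by lithium tert-butyl peroxide gives the ynolate, and the hard, bulky silyl triflate should silylate 20 on oxygen, as in the established one-flask preparation of triisopropylsiloxyalkynes from terminal alkynes.

**Step 8**
Reactants: 16 2-diazo-1-[(2R,3R)-3-(methoxymethoxy)-2-[3,4,5-tris(benzyloxy)phenyl]-3,4-dihydro-2H-pyran-6-yl]ethan-1-one; 21 (triisopropylsiloxy)ethyne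
Product: 26 (2R,3R)-3-(methoxymethoxy)-7-(triisopropylsilyloxy)-2-[3,4,5-tris(benzyloxy)phenyl]chroman-5-ol, via vinylketene 22 (not isolated), via vinylcyclobutenone 23 (not isolated), via dienylketene 24 (not isolated), via cyclohexadienone 25 (not isolated)
Conditions: 21 (2.5 equiv), hν (medium-pressure Hg lamp, Pyrex filter), degassed ClCH2CH2Cl, 25 °C; then 80 °C
Reagents that add atoms: none
Why: Light expels N2 from 16 and the pyranyl carbon C8a shifts from the acyl carbon to the diazo carbon C8 (photo-Wolff rearrangement, new C8–C8a bond), so vinylketene 22 carries the future C5 as its carbonyl carbon. The polarised alkyne 21 then adds across the ketene C=C in a [2+2] cycloaddition in which its unsubstituted, nucleophilic carbon bonds to the electrophilic ketene carbon (C5–C6) and its silyloxy carbon bonds to C8 (C7–C8), and this electronic match is the regiocontrol the step needs, since it places the silyl ether at C7, meta to the new hydroxyl. Heating opens 23 by reversible 4π electrocyclic cleavage of C5–C8 to dienylketene 24, ring A closes by 6π electrocyclisation of the ketene carbon onto C4a (C4a–C5), a closure that is polarity-matched because C4a is the β-carbon of the ring C enol ether, and dienone 25 tautomerises to the phenol. This is the diazo ketone version of the Danheiser benzannulation, whose usual partners are cycloalkenyl diazomethyl ketones and triisopropylsiloxyalkynes and whose products are resorcinol monosilyl ethers. No lasting stereocentre is created (the sp3 centres at C8 in 23 and at C4a in 25 disappear on ring opening and on aromatisation), and C2 and C3 lie outside the reacting π system, so the cis (2R,3R) array is carried through. The Pyrex cut-off keeps short-wave light away from the benzyl aryl ether chromophores, and the excess of 21 should outrun acylation of the product phenol by 22.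

**Step 9**
Reactants: 26 (2R,3R)-3-(methoxymethoxy)-7-(triisopropylsilyloxy)-2-[3,4,5-tris(benzyloxy)phenyl]chroman-5-ol
Product: 27 (2R,3R)-7-(triisopropylsilyloxy)-2-[3,4,5-tris(benzyloxy)phenyl]chroman-3,5-diol
Conditions: ZnBr2, n-PrSH, CH2Cl2, 0 °C
Reagents that add atoms: none
Why: Lewis acid/thiol cleavage of a methoxymethyl ether: ZnBr2 activates the acetal and the thiol captures the CH2 unit as a dithioacetal, so no formaldehyde equivalent remains to attack the nucleophilic ring A, while the aryl silyl ether, the benzyl ethers and the C2–O1 bond should survive the short, cold exposure.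

**Step 10**
Reactants: 27 (2R,3R)-7-(triisopropylsilyloxy)-2-[3,4,5-tris(benzyloxy)phenyl]chroman-3,5-diol; 28 3,4,5-tris(benzyloxy)benzoic acid
Product: 29 (2R,3R)-7-(triisopropylsilyloxy)-2-[3,4,5-tris(benzyloxy)phenyl]chroman-3,5-diyl bis[3,4,5-tris(benzyloxy)benzoate]
Conditions: 28 (2.5 equiv), DCC, DMAP, CH2Cl2, rt
Reagents that add atoms: none
Why: Steglich esterification acylates the C5 phenol and the axial C3 alcohol in one operation, the only other ring A oxygen (O7) being blocked as its silyl ether.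

**Step 11**
Reactants: 29 (2R,3R)-7-(triisopropylsilyloxy)-2-[3,4,5-tris(benzyloxy)phenyl]chroman-3,5-diyl bis[3,4,5-tris(benzyloxy)benzoate]
Product: 30 (2R,3R)-7-hydroxy-2-[3,4,5-tris(benzyloxy)phenyl]chroman-3,5-diyl bis[3,4,5-tris(benzyloxy)benzoate]
Conditions: Bu4NF, AcOH (equimolar), THF, 0 °C
Reagents that add atoms: none
Why: Fluoride cleaves the phenolic Si–O bond, and the acetic acid buffer keeps the liberated C7 phenoxide protonated, so neither gallate ester is cleaved or transferred.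

**Step 12**
Reactants: 30 (2R,3R)-7-hydroxy-2-[3,4,5-tris(benzyloxy)phenyl]chroman-3,5-diyl bis[3,4,5-tris(benzyloxy)benzoate]
Product: 31 epigallocatechin 3,5-digallate
Conditions: H2 (1 atm), Pd(OH)2/C, THF–MeOH, rt
Reagents that add atoms: none
Why: Catalytic hydrogenolysis removes all nine benzyl ethers under neutral conditions that are routine for galloylated flavan-3-ols and leave the esters, the C2–O1 bond and both stereocentres intact.

**Compound list**

1 | 3,4,5-tris(benzyloxy)benzaldehyde | O=Cc1cc(OCc2ccccc2)c(OCc2ccccc2)c(OCc2ccccc2)c1 | starting material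
2 | allyl methoxymethyl ether | C=CCOCOC | starting material
3 | (−)-B-methoxydiisopinocampheylborane | COB([C@@H]1C[C@@H]2C[C@H]([C@H]1C)C2(C)C)[C@@H]1C[C@@H]2C[C@H]([C@H]1C)C2(C)C | starting material
4 | (Z)-[3-(methoxymethoxy)allyl]lithium (not isolated) | [Li]C/C=C\OCOC | intermediate
5 | (Z)-[3-(methoxymethoxy)allyl]diisopinocampheylborane (not isolated) | COCO/C=C\CB([C@@H]1C[C@@H]2C[C@H]([C@H]1C)C2(C)C)[C@@H]1C[C@@H]2C[C@H]([C@H]1C)C2(C)C | intermediate
6 | (1R,2R)-2-(methoxymethoxy)-1-[3,4,5-tris(benzyloxy)phenyl]but-3-en-1-ol | C=C[C@@H](OCOC)[C@@H](c1cc(OCc2ccccc2)c(OCc2ccccc2)c(OCc2ccccc2)c1)O | intermediate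
7 | (4R,5R)-5-hydroxy-4-(methoxymethoxy)-5-[3,4,5-tris(benzyloxy)phenyl]pentanal (not isolated) | O=CCC[C@@H](OCOC)[C@@H](c1cc(OCc2ccccc2)c(OCc2ccccc2)c(OCc2ccccc2)c1)O | intermediate
8 | (5R,6R)-5-(methoxymethoxy)-6-[3,4,5-tris(benzyloxy)phenyl]oxan-2-ol, both anomers | OC1CC[C@@H](OCOC)[C@@H](c2cc(OCc3ccccc3)c(OCc3ccccc3)c(OCc3ccccc3)c2)O1 | intermediate
9 | (5R,6R)-5-(methoxymethoxy)-6-[3,4,5-tris(benzyloxy)phenyl]oxan-2-one | O=C1CC[C@@H](OCOC)[C@@H](c2cc(OCc3ccccc3)c(OCc3ccccc3)c(OCc3ccccc3)c2)O1 | intermediate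
10 | potassium enolate of 9 (not isolated) | [K+].[O-]C1=CC[C@@H](OCOC)[C@@H](c2cc(OCc3ccccc3)c(OCc3ccccc3)c(OCc3ccccc3)c2)O1 | intermediate
11 | (2R,3R)-3-(methoxymethoxy)-2-[3,4,5-tris(benzyloxy)phenyl]-3,4-dihydro-2H-pyran-6-yl diphenyl phosphate | O=P(Oc1ccccc1)(Oc1ccccc1)OC1=CC[C@@H](OCOC)[C@@H](c2cc(OCc3ccccc3)c(OCc3ccccc3)c(OCc3ccccc3)c2)O1 | intermediate
12 | (2R,3R)-6-(1-ethoxyethenyl)-3-(methoxymethoxy)-2-[3,4,5-tris(benzyloxy)phenyl]-3,4-dihydro-2H-pyran (not isolated) | C=C(OCC)C1=CC[C@@H](OCOC)[C@@H](c2cc(OCc3ccccc3)c(OCc3ccccc3)c(OCc3ccccc3)c2)O1 | intermediate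
13 | 1-[(2R,3R)-3-(methoxymethoxy)-2-[3,4,5-tris(benzyloxy)phenyl]-3,4-dihydro-2H-pyran-6-yl]ethan-1-one | CC(=O)C1=CC[C@@H](OCOC)[C@@H](c2cc(OCc3ccccc3)c(OCc3ccccc3)c(OCc3ccccc3)c2)O1 | intermediate
14 | lithium enolate of 13 (not isolated) | [Li+].C=C([O-])C1=CC[C@@H](OCOC)[C@@H](c2cc(OCc3ccccc3)c(OCc3ccccc3)c(OCc3ccccc3)c2)O1 | intermediate
15 | 4,4,4-trifluoro-1-[(2R,3R)-3-(methoxymethoxy)-2-[3,4,5-tris(benzyloxy)phenyl]-3,4-dihydro-2H-pyran-6-yl]butane-1,3-dione (not isolated) | O=C(CC(=O)C(F)(F)F)C1=CC[C@@H](OCOC)[C@@H](c2cc(OCc3ccccc3)c(OCc3ccccc3)c(OCc3ccccc3)c2)O1 | intermediate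
16 | 2-diazo-1-[(2R,3R)-3-(methoxymethoxy)-2-[3,4,5-tris(benzyloxy)phenyl]-3,4-dihydro-2H-pyran-6-yl]ethan-1-one | [N-]=[N+]=CC(=O)C1=CC[C@@H](OCOC)[C@@H](c2cc(OCc3ccccc3)c(OCc3ccccc3)c(OCc3ccccc3)c2)O1 | intermediate
17 | acetylene | C#C | starting material
18 | triisopropylsilyl trifluoromethanesulfonate | CC(C)[Si](OS(=O)(=O)C(F)(F)F)(C(C)C)C(C)C | starting material
19 | lithium acetylide (not isolated) | [Li+].[C-]#C | intermediate
20 | lithium ethynolate (not isolated) | [Li+].[O-]C#C | intermediate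
21 | (triisopropylsiloxy)ethyne | C#CO[Si](C(C)C)(C(C)C)C(C)C | intermediate
22 | 2-[(2R,3R)-3-(methoxymethoxy)-2-[3,4,5-tris(benzyloxy)phenyl]-3,4-dihydro-2H-pyran-6-yl]ethen-1-one, the vinylketene (not isolated) | O=C=CC1=CC[C@@H](OCOC)[C@@H](c2cc(OCc3ccccc3)c(OCc3ccccc3)c(OCc3ccccc3)c2)O1 | intermediate
23 | 4-[(2R,3R)-3-(methoxymethoxy)-2-[3,4,5-tris(benzyloxy)phenyl]-3,4-dihydro-2H-pyran-6-yl]-3-(triisopropylsilyloxy)cyclobut-2-en-1-one, both epimers at the ring sp3 carbon (not isolated) | O=C1C=C(O[Si](C(C)C)(C(C)C)C(C)C)C1C2=CC[C@@H](OCOC)[C@@H](c3cc(OCc4ccccc4)c(OCc4ccccc4)c(OCc4ccccc4)c3)O2 | intermediate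
24 | 4-[(2R,3R)-3-(methoxymethoxy)-2-[3,4,5-tris(benzyloxy)phenyl]-3,4-dihydro-2H-pyran-6-yl]-3-(triisopropylsilyloxy)buta-1,3-dien-1-one, C6 and C8a cis across C7=C8 (not isolated) | O=C=C/C(O[Si](C(C)C)(C(C)C)C(C)C)=C\C1=CC[C@@H](OCOC)[C@@H](c2cc(OCc3ccccc3)c(OCc3ccccc3)c(OCc3ccccc3)c2)O1 | intermediate
25 | (2R,3R)-3-(methoxymethoxy)-7-(triisopropylsilyloxy)-2-[3,4,5-tris(benzyloxy)phenyl]-2,3,4,4a-tetrahydro-5H-chromen-5-one (not isolated) | O=C1C=C(O[Si](C(C)C)(C(C)C)C(C)C)C=C2C1C[C@@H](OCOC)[C@@H](c3cc(OCc4ccccc4)c(OCc4ccccc4)c(OCc4ccccc4)c3)O2 | intermediate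
26 | (2R,3R)-3-(methoxymethoxy)-7-(triisopropylsilyloxy)-2-[3,4,5-tris(benzyloxy)phenyl]chroman-5-ol | Oc1cc(O[Si](C(C)C)(C(C)C)C(C)C)cc2c1C[C@@H](OCOC)[C@@H](c1cc(OCc3ccccc3)c(OCc3ccccc3)c(OCc3ccccc3)c1)O2 | intermediate
27 | (2R,3R)-7-(triisopropylsilyloxy)-2-[3,4,5-tris(benzyloxy)phenyl]chroman-3,5-diol | Oc1cc(O[Si](C(C)C)(C(C)C)C(C)C)cc2c1C[C@@H](O)[C@@H](c1cc(OCc3ccccc3)c(OCc3ccccc3)c(OCc3ccccc3)c1)O2 | intermediate
28 | 3,4,5-tris(benzyloxy)benzoic acid | OC(=O)c1cc(OCc2ccccc2)c(OCc2ccccc2)c(OCc2ccccc2)c1 | starting material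
29 | (2R,3R)-7-(triisopropylsilyloxy)-2-[3,4,5-tris(benzyloxy)phenyl]chroman-3,5-diyl bis[3,4,5-tris(benzyloxy)benzoate] | O=C(Oc1cc(O[Si](C(C)C)(C(C)C)C(C)C)cc2c1C[C@@H](OC(=O)c1cc(OCc3ccccc3)c(OCc3ccccc3)c(OCc3ccccc3)c1)[C@@H](c1cc(OCc3ccccc3)c(OCc3ccccc3)c(OCc3ccccc3)c1)O2)c1cc(OCc2ccccc2)c(OCc2ccccc2)c(OCc2ccccc2)c1 | intermediate
30 | (2R,3R)-7-hydroxy-2-[3,4,5-tris(benzyloxy)phenyl]chroman-3,5-diyl bis[3,4,5-tris(benzyloxy)benzoate] | O=C(Oc1cc(O)cc2c1C[C@@H](OC(=O)c1cc(OCc3ccccc3)c(OCc3ccccc3)c(OCc3ccccc3)c1)[C@@H](c1cc(OCc3ccccc3)c(OCc3ccccc3)c(OCc3ccccc3)c1)O2)c1cc(OCc2ccccc2)c(OCc2ccccc2)c(OCc2ccccc2)c1 | intermediate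
31 | epigallocatechin 3,5-digallate, (2R,3R)-7-hydroxy-2-(3,4,5-trihydroxyphenyl)chroman-3,5-diyl bis(3,4,5-trihydroxybenzoate) | O=C(Oc1cc(O)cc2c1C[C@@H](OC(=O)c1cc(O)c(O)c(O)c1)[C@@H](c1cc(O)c(O)c(O)c1)O2)c1cc(O)c(O)c(O)c1 | target

**Step count**

- Total step count: 12.
- Longest linear sequence: 11 (steps 1 to 6 and 8 to 12). Step 7 is a one-step side branch.

**Steps most likely to fail**

1. **Step 8 (key step).**
   - What may go wrong: the aryl chromophores may screen the diazo ketone and slow the photolysis. Carbene reactions may compete with the 1,2-shift. The ketene may be consumed by acylating phenol that has already formed.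
   - Fallback (sets out from 9, returns at 26): the same vinylketene 22 is generated in the dark by 1,4-dehydrochlorination of an unsaturated acid chloride, a classical source of vinylketenes. Addition of the lithium enolate of ethyl acetate (LiN(iPr)2, EtOAc, THF, −78 °C) to 9 should give the hemiketal ethyl 2-[(5R,6R)-2-hydroxy-5-(methoxymethoxy)-6-[3,4,5-tris(benzyloxy)phenyl]oxan-2-yl]acetate F1. MsCl/Et3N dehydrates it to the β-alkoxyacrylate ethyl 2-[(5R,6R)-5-(methoxymethoxy)-6-[3,4,5-tris(benzyloxy)phenyl]oxan-2-ylidene]acetate F2. LiOH (THF–H2O) gives 2-[(5R,6R)-5-(methoxymethoxy)-6-[3,4,5-tris(benzyloxy)phenyl]oxan-2-ylidene]acetic acid F3. 1-Chloro-N,N,2-trimethylprop-1-en-1-amine (CH2Cl2, 0 °C) converts it under neutral conditions to 2-[(5R,6R)-5-(methoxymethoxy)-6-[3,4,5-tris(benzyloxy)phenyl]oxan-2-ylidene]acetyl chloride F4. Slow addition of F4 to Et3N and 21 in toluene at 80 to 110 °C removes HCl (γ-hydrogen at C4a), and 22 then runs through 23, 24 and 25 to 26. This path makes steps 4 to 6 unnecessary.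

2. **Step 7.**
   - What may go wrong: the monolithium acetylide may disproportionate on warming. The unsubstituted ynolate may be silylated on carbon instead of oxygen, because no substituent shields that carbon.
   - Fallback (sets out from 18, returns at 26): the carbon terminus is blocked by a trimethylsilyl group that is removed after the annulation. (Trimethylsilyl)diazomethane is treated with n-BuLi and then CO (1 atm, THF, −78 °C) to give lithium 2-(trimethylsilyl)ethynolate F5. With 18, crowding at carbon forces O-silylation to 1-(triisopropylsiloxy)-2-(trimethylsilyl)ethyne F6. Under the conditions of step 8, 16 and F6 should give (2R,3R)-3-(methoxymethoxy)-6-(trimethylsilyl)-7-(triisopropylsilyloxy)-2-[3,4,5-tris(benzyloxy)phenyl]chroman-5-ol F7, since the silyloxy and silyl groups both direct the ketene carbon to the same alkyne carbon. Ipso-protodesilylation of this very electron-rich arylsilane (CF3CO2H, 2 equiv, CH2Cl2, 0 °C) leads to 26.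

3. **Step 9.**
   - What may go wrong: the phenolic silyl ether may be lost. The Lewis acid may open the benzylic C2–O1 bond, leading to epimerisation at C2 or thiol capture. The released one-carbon fragment may attack ring A electrophilically.
   - Fallback (sets out from 26, returns at 29): the two esters are introduced one after the other, so that ring A is deactivated before the acetal is touched. Steglich esterification of 26 with one equivalent of 28 (DCC, DMAP, CH2Cl2) gives (2R,3R)-3-(methoxymethoxy)-7-(triisopropylsilyloxy)-2-[3,4,5-tris(benzyloxy)phenyl]chroman-5-yl 3,4,5-tris(benzyloxy)benzoate F8. Me2BBr (CH2Cl2, −78 °C, then aqueous NaHCO3) cleaves the acetal at low temperature to give (2R,3R)-3-hydroxy-7-(triisopropylsilyloxy)-2-[3,4,5-tris(benzyloxy)phenyl]chroman-5-yl 3,4,5-tris(benzyloxy)benzoate F9. A second esterification with 28 gives 29.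

**Further compounds**

F1 | step 8 | ethyl 2-[(5R,6R)-2-hydroxy-5-(methoxymethoxy)-6-[3,4,5-tris(benzyloxy)phenyl]oxan-2-yl]acetate | CCOC(=O)CC1(O)CC[C@@H](OCOC)[C@@H](c2cc(OCc3ccccc3)c(OCc3ccccc3)c(OCc3ccccc3)c2)O1
F2 | step 8 | ethyl 2-[(5R,6R)-5-(methoxymethoxy)-6-[3,4,5-tris(benzyloxy)phenyl]oxan-2-ylidene]acetate | CCOC(=O)C=C1CC[C@@H](OCOC)[C@@H](c2cc(OCc3ccccc3)c(OCc3ccccc3)c(OCc3ccccc3)c2)O1
F3 | step 8 | 2-[(5R,6R)-5-(methoxymethoxy)-6-[3,4,5-tris(benzyloxy)phenyl]oxan-2-ylidene]acetic acid | OC(=O)C=C1CC[C@@H](OCOC)[C@@H](c2cc(OCc3ccccc3)c(OCc3ccccc3)c(OCc3ccccc3)c2)O1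
F4 | step 8 | 2-[(5R,6R)-5-(methoxymethoxy)-6-[3,4,5-tris(benzyloxy)phenyl]oxan-2-ylidene]acetyl chloride | ClC(=O)C=C1CC[C@@H](OCOC)[C@@H](c2cc(OCc3ccccc3)c(OCc3ccccc3)c(OCc3ccccc3)c2)O1
F5 | step 7 | lithium 2-(trimethylsilyl)ethynolate | [Li+].[O-]C#C[Si](C)(C)C
F6 | step 7 | 1-(triisopropylsiloxy)-2-(trimethylsilyl)ethyne | C[Si](C)(C)C#CO[Si](C(C)C)(C(C)C)C(C)C
F7 | step 7 | (2R,3R)-3-(methoxymethoxy)-6-(trimethylsilyl)-7-(triisopropylsilyloxy)-2-[3,4,5-tris(benzyloxy)phenyl]chroman-5-ol | Oc1c([Si](C)(C)C)c(O[Si](C(C)C)(C(C)C)C(C)C)cc2c1C[C@@H](OCOC)[C@@H](c1cc(OCc3ccccc3)c(OCc3ccccc3)c(OCc3ccccc3)c1)O2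
F8 | step 9 | (2R,3R)-3-(methoxymethoxy)-7-(triisopropylsilyloxy)-2-[3,4,5-tris(benzyloxy)phenyl]chroman-5-yl 3,4,5-tris(benzyloxy)benzoate | O=C(Oc1cc(O[Si](C(C)C)(C(C)C)C(C)C)cc2c1C[C@@H](OCOC)[C@@H](c1cc(OCc3ccccc3)c(OCc3ccccc3)c(OCc3ccccc3)c1)O2)c1cc(OCc2ccccc2)c(OCc2ccccc2)c(OCc2ccccc2)c1
F9 | step 9 | (2R,3R)-3-hydroxy-7-(triisopropylsilyloxy)-2-[3,4,5-tris(benzyloxy)phenyl]chroman-5-yl 3,4,5-tris(benzyloxy)benzoate | O=C(Oc1cc(O[Si](C(C)C)(C(C)C)C(C)C)cc2c1C[C@@H](O)[C@@H](c1cc(OCc3ccccc3)c(OCc3ccccc3)c(OCc3ccccc3)c1)O2)c1cc(OCc2ccccc2)c(OCc2ccccc2)c(OCc2ccccc2)c1
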